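## Retrosynth overview

1. Target 20 ⇐ alkenyl bromide 19 (radical hydrogenation puts H on the open face and leaves Br on the hindered face) ⇐ cyclohexenol 18 (oxygen-directed Br/Cl addition) ⇐ ring ketone 16 via enol triflate 17.
2. Six-membered ring (formed second): ring-closing metathesis of diene 15. Its carbinol stereocentre comes from endo allylation of a camphor-like, oxygen-bridged oxocarbenium ion generated from 1,4-diketone 13; the oxygen bridge is temporary.
3. Five-membered ring (formed first, key step): symmetric bis-silyl ether 5 + chiral vinyl ether 7 → 10. Allyl cation/vinyl ether union makes the CH2–CH2 bond, Prins closure makes the CH(O)–CMe2 bond, and a pinacol methyl shift completes the quaternary carbon.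
4. Enabling feature: in the cyclopentane, the methyl-bearing quaternary carbon lies between the CMe2 carbon and a ring CH2 and carries the carbinol carbon of the cyclohexane. This C(CH3)–C(O) pair is a pinacol retron, and the opposite CHBr–CH2 edge is a vinyl ether in disguise (C–Br ⇐ C=O ⇐ C–OR).
5. 5 comes from 3-hydroxy-3-methylbutan-2-one by a Shapiro reaction with acetone.

Key step: step 4

Assumption (remark on the chemistry): the 1-phenylethoxy group is taken to shield one oxocarbenium face (attack anti to phenyl); the enantiomer of 6 that leads to (1R,3R)-10 is assigned by a test reaction.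

## Route

Step 1
Reactants: 1 3-hydroxy-3-methylbutan-2-one
Product: 2 N'-(3-hydroxy-3-methylbutan-2-ylidene)-2,4,6-tri(propan-2-yl)benzenesulfonohydrazide
Conditions: 2,4,6-triisopropylbenzenesulfonyl hydrazide, MeOH, cat. HCl, rt
Reagents that add atoms: 2,4,6-triisopropylbenzenesulfonyl hydrazide, NNS(=O)(=O)c1c(C(C)C)cc(C(C)C)cc1C(C)C
Why: Condensation of the ketone with the sulfonyl hydrazide (hydrazone formation) gives the Shapiro precursor; no stereocentre is involved.

Step 2
Reactants: 2 N'-(3-hydroxy-3-methylbutan-2-ylidene)-2,4,6-tri(propan-2-yl)benzenesulfonohydrazide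
Product: 5 2,4-dimethyl-3-methylidene-2,4-bis(triethylsilyloxy)pentane, via lithium 3-lithio-2-methylbut-3-en-2-olate 3 (not isolated), via dilithium 2,4-dimethyl-3-methylidenepentane-2,4-diolate 4 (not isolated)
Conditions: n-BuLi (3.05 equiv), THF, −78 to 0 °C; acetone, −78 °C; Et3SiOTf (2.3 equiv), −78 °C to rt
Reagents that add atoms: acetone, CC(C)=O; triethylsilyl trifluoromethanesulfonate, CC[Si](CC)(CC)OS(=O)(=O)C(F)(F)F
Why: Shapiro reaction: the trianion loses sulfinate and N2 to give the alkenyllithium on the only side that has α-hydrogens, this adds to acetone, and both tertiary Li alkoxides are capped by the silyl triflate; the product has a mirror plane and no stereocentre.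

Step 3
Reactants: 6 1-phenylethanol
Product: 7 [1-(ethenyloxy)ethyl]benzene
Conditions: Pd(OAc)2 (2 mol %), 4,7-diphenyl-1,10-phenanthroline (2 mol %), butyl vinyl ether (solvent), air, 60 °C
Reagents that add atoms: butyl vinyl ether, C=COCCCC
Why: Pd-catalysed transfer vinylation (transetherification) moves the vinyl group onto the alcohol oxygen and leaves the benzylic stereocentre untouched.

Step 4
Reactants: 5 2,4-dimethyl-3-methylidene-2,4-bis(triethylsilyloxy)pentane; 7 [1-(ethenyloxy)ethyl]benzene
Product: 10 1-[(1R,3R)-1,2,2-trimethyl-3-(1-phenylethoxy)cyclopentyl]ethan-1-one, via 1,1-dimethylallyl cation 8 (not isolated), via oxocarbenium ion 9 (not isolated)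
Conditions: Et3SiOTf (0.2 equiv), 2,6-di-tert-butyl-4-methylpyridine (0.3 equiv), CH2Cl2, −78 °C, slow addition of 7 (1.3 equiv, enantiomer giving the (1R,3R)-cyclopentane), then −78 to −40 °C; major diastereomer separated by chromatography
Reagents that add atoms: none
Why: Proposed new method: Et3SiOTf ionises one of the two equivalent tertiary allylic silyl ethers of 5 to allyl cation 8, whose unhindered CH2 terminus is captured by the CH2 carbon of vinyl ether 7 (first new bond, CH2–CH2) to give oxocarbenium ion 9; the tetrasubstituted alkene of 9 then attacks the oxocarbenium carbon through its CMe2 carbon (second new bond, CH(OR)–CMe2), and the developing tertiary cation is quenched by a 1,2-methyl shift from the neighbouring silyloxy carbon (pinacol termination), which creates the methyl-bearing quaternary stereocentre and the acetyl group and releases Et3Si+ so that the silyl triflate turns over. The closest known reaction types are the Lewis-acid [3+2] annulation of allyl cations with enol ethers and the pinacol-terminated Prins cyclisation of alkenyl silyl ethers onto oxocarbenium ions; new is their merger in one intermolecular operation. The only ring closed is the cyclopentane, by a 5-endo-trig cation–olefin closure. Two stereocentres arise: the ether carbon is set by the 1-phenylethyl group, which blocks one face of the oxocarbenium ion, and the quaternary carbon follows from it because addition across the alkene is anti (ring bond on one face, migrating methyl on the other) and the bulky alkoxy group takes the outward position, trans to the acetyl group. The step needs capture of 8 at its CH2 end and not at its CMe2 end, secured by the congestion of the fully substituted terminus next to the silyloxy-bearing substituent, and ring closure before a second vinyl ether adds, secured by slow addition of 7 and the intramolecular nature of the closure.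

Step 5
Reactants: 10 1-[(1R,3R)-1,2,2-trimethyl-3-(1-phenylethoxy)cyclopentyl]ethan-1-one
Product: 11 1-[(1R,3R)-3-hydroxy-1,2,2-trimethylcyclopentyl]ethan-1-one
Conditions: H2 (1 atm), Pd(OH)2/C, EtOAc, rt
Reagents that add atoms: none
Why: Catalytic hydrogenolysis of the benzylic ether removes the auxiliary as ethylbenzene without touching the ketone or either ring stereocentre.

Step 6
Reactants: 11 1-[(1R,3R)-3-hydroxy-1,2,2-trimethylcyclopentyl]ethan-1-one
Product: 12 1-[(1R,3R)-3-hydroxy-1,2,2-trimethylcyclopentyl]-4-methylpent-4-en-1-one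
Conditions: LiN(i-Pr)2 (2.2 equiv), THF, −78 °C; 3-bromo-2-methylprop-1-ene (1.1 equiv), −78 to 0 °C; H2O
Reagents that add atoms: 3-bromo-2-methylprop-1-ene, C=C(C)CBr
Why: Enolate alkylation: the ketone can enolise only toward its methyl group because the other α-carbon is quaternary, the second equivalent of base holds the alcohol as a hindered alkoxide, and the allylic bromide alkylates carbon.

Step 7
Reactants: 12 1-[(1R,3R)-3-hydroxy-1,2,2-trimethylcyclopentyl]-4-methylpent-4-en-1-one
Product: 13 (3R)-2,2,3-trimethyl-3-(4-methylpent-4-enoyl)cyclopentan-1-one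
Conditions: (n-Pr4N)RuO4 (5 mol %), N-methylmorpholine N-oxide (1.5 equiv), 4 Å molecular sieves, CH2Cl2, rt
Reagents that add atoms: none
Why: Ley–Griffith oxidation of the secondary alcohol to the ketone, which deliberately erases the relay stereocentre and provides the second carbonyl group needed in step 8.

Step 8
Reactants: 13 (3R)-2,2,3-trimethyl-3-(4-methylpent-4-enoyl)cyclopentan-1-one
Product: 15 (3R)-3-[(4R)-4-hydroxy-7-methylocta-1,7-dien-4-yl]-2,2,3-trimethylcyclopentan-1-one, via bridged trimethylsilyl ketal 14 (not isolated)
Conditions: allyltrimethylsilane (4 equiv), Me3SiOTf (0.3 equiv), 2,6-di-tert-butyl-4-methylpyridine (0.4 equiv), CH2Cl2, −78 to −30 °C; then 1 M HCl, THF, 0 °C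
Reagents that add atoms: allyltrimethylsilane, C=CC[Si](C)(C)C
Why: Proposed new method: Me3SiOTf silylates the ring ketone and the side-chain carbonyl oxygen closes onto it (the reverse mode would need a bridgehead oxocarbenium ion), so only the side-chain carbon becomes an oxygen-bridged bicyclic oxocarbenium ion, a 3-oxa analogue of O-activated camphor; allyltrimethylsilane adds to it from the endo face, anti to the CMe2 bridge, as nucleophiles do with camphor, which sets the (R)-carbinol, and aqueous acid opens silyl ketal 14 back to the ring ketone and the tertiary alcohol; the closest known reaction types are the Hosomi–Sakurai allylation of cyclic oxocarbenium ions and carbonyl participation in acid-activated 1,4-diketones.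

Step 9
Reactants: 15 (3R)-3-[(4R)-4-hydroxy-7-methylocta-1,7-dien-4-yl]-2,2,3-trimethylcyclopentan-1-one
Product: 16 (3R)-3-[(1R)-1-hydroxy-4-methylcyclohex-3-en-1-yl]-2,2,3-trimethylcyclopentan-1-one
Conditions: second-generation Grubbs catalyst, (H2IMes)(PCy3)Cl2Ru=CHPh (5 mol %), CH2Cl2 (0.01 M), 40 °C
Reagents that add atoms: none
Why: Ring-closing metathesis between the monosubstituted and the 1,1-disubstituted alkene closes the six-membered ring as its trisubstituted alkene and releases ethene; no stereocentre is touched.

Step 10
Reactants: 16 (3R)-3-[(1R)-1-hydroxy-4-methylcyclohex-3-en-1-yl]-2,2,3-trimethylcyclopentan-1-one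
Product: 17 (4R)-4-[(1R)-1-hydroxy-4-methylcyclohex-3-en-1-yl]-4,5,5-trimethylcyclopent-1-en-1-yl trifluoromethanesulfonate
Conditions: KN(SiMe3)2 (2.2 equiv), THF, −78 °C; PhNTf2 (1.1 equiv), −78 to −20 °C; H2O
Reagents that add atoms: N-phenylbis(trifluoromethanesulfonimide), O=S(=O)(N(c1ccccc1)S(=O)(=O)C(F)(F)F)C(F)(F)F
Why: Enol triflate formation: the ring ketone has a single enolisable CH2, and the hindered tertiary K alkoxide formed by the second equivalent of base is not sulfonylated.

Step 11
Reactants: 17 (4R)-4-[(1R)-1-hydroxy-4-methylcyclohex-3-en-1-yl]-4,5,5-trimethylcyclopent-1-en-1-yl trifluoromethanesulfonate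
Product: 18 (1R)-1-[(1R)-3-bromo-1,2,2-trimethylcyclopent-3-en-1-yl]-4-methylcyclohex-3-en-1-ol
Conditions: Ni(OAc)2·4H2O (10 mol %), 1,5-cyclooctadiene (20 mol %), Zn (20 mol %), LiBr (3 equiv), DMA/THF 1:3, rt
Reagents that add atoms: lithium bromide, [Li+].[Br-]
Why: Ni-catalysed halogen exchange of an enol triflate (oxidative addition, triflate–bromide exchange, reductive elimination) gives the alkenyl bromide with the double bond in place, and it is run before any alkyl halide is present.

Step 12
Reactants: 18 (1R)-1-[(1R)-3-bromo-1,2,2-trimethylcyclopent-3-en-1-yl]-4-methylcyclohex-3-en-1-ol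
Product: 19 (1R,3S,4S)-3-bromo-1-[(1R)-3-bromo-1,2,2-trimethylcyclopent-3-en-1-yl]-4-chloro-4-methylcyclohexan-1-ol
Conditions: NBS (1.1 equiv), ClTi(O-i-Pr)3 (1.3 equiv), CH2Cl2, −20 °C; then H2O
Reagents that add atoms: N-bromosuccinimide, O=C1CCC(=O)N1Br; chlorotitanium triisopropoxide, CC(C)O[Ti](Cl)(OC(C)C)OC(C)C
Why: Proposed new method: the tertiary alcohol exchanges onto titanium, the bromonium ion forms reversibly on the ring face anti to the Ti-bound oxygen, and the titanium-bound chloride is delivered across the ring to the methyl-bearing carbon from the oxygen face (boat-like, as in 1,4-cineole formation), which gives Br trans and Cl cis to the hydroxyl with Markovnikov regiochemistry, whereas an undirected addition to this conformationally locked ring would open diaxially to the other diastereomer; the electron-poor, hindered alkenyl bromide does not react; the closest known reaction type is the NBS/ClTi(O-i-Pr)3 bromochlorination of allylic alcohols with chloride delivery from the bound titanium.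

Step 13
Reactants: 19 (1R,3S,4S)-3-bromo-1-[(1R)-3-bromo-1,2,2-trimethylcyclopent-3-en-1-yl]-4-chloro-4-methylcyclohexan-1-ol
Product: 20 (1R,3S,4S)-3-bromo-1-[(1R,3S)-3-bromo-1,2,2-trimethylcyclopentyl]-4-chloro-4-methylcyclohexan-1-ol
Conditions: Mn(dpm)3 [tris(2,2,6,6-tetramethylheptane-3,5-dionato)manganese] (10 mol %), PhSiH3 (1.5 equiv), t-BuOOH (1.5 equiv), i-PrOH, rt
Reagents that add atoms: none
Why: Hydrogenation by metal-hydride hydrogen atom transfer, a reaction type that reduces alkenyl halides to alkyl halides without loss of halogen: hydrogen adds first to the CH carbon, and the α-bromo radical then takes its hydrogen on the less hindered face, opposite to the cyclohexyl group, so that bromine ends cis to that ring, which is the (S) configuration.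

## Compound list

1 | 3-hydroxy-3-methylbutan-2-one | CC(=O)C(C)(C)O | starting material
2 | N'-(3-hydroxy-3-methylbutan-2-ylidene)-2,4,6-tri(propan-2-yl)benzenesulfonohydrazide | CC(=NNS(=O)(=O)c1c(C(C)C)cc(C(C)C)cc1C(C)C)C(C)(C)O | intermediate
3 | lithium 3-lithio-2-methylbut-3-en-2-olate | [Li]C(=C)C(C)(C)O[Li] | intermediate
4 | dilithium 2,4-dimethyl-3-methylidenepentane-2,4-diolate | [Li]OC(C)(C)C(=C)C(C)(C)O[Li] | intermediate
5 | 2,4-dimethyl-3-methylidene-2,4-bis(triethylsilyloxy)pentane | C=C(C(C)(C)O[Si](CC)(CC)CC)C(C)(C)O[Si](CC)(CC)CC | intermediate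
6 | 1-phenylethanol (one enantiomer; auxiliary stereochemistry not shown here or in 7, 9, 10 and F2) | CC(O)c1ccccc1 | starting material
7 | [1-(ethenyloxy)ethyl]benzene | C=COC(C)c1ccccc1 | intermediate
8 | 2-methyl-3-[2-(triethylsilyloxy)propan-2-yl]but-3-en-2-ylium (1,1-dimethylallyl cation) | C=C([C+](C)C)C(C)(C)O[Si](CC)(CC)CC | intermediate
9 | O-(1-phenylethyl) oxocarbenium ion of 5-methyl-4-[2-(triethylsilyloxy)propan-2-yl]hex-4-enal | CC(c1ccccc1)[O+]=CCCC(=C(C)C)C(C)(C)O[Si](CC)(CC)CC | intermediate
10 | 1-[(1R,3R)-1,2,2-trimethyl-3-(1-phenylethoxy)cyclopentyl]ethan-1-one | CC1(C)[C@H](OC(C)c2ccccc2)CC[C@@]1(C)C(C)=O | intermediate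
11 | 1-[(1R,3R)-3-hydroxy-1,2,2-trimethylcyclopentyl]ethan-1-one | CC1(C)[C@H](O)CC[C@@]1(C)C(C)=O | intermediate
12 | 1-[(1R,3R)-3-hydroxy-1,2,2-trimethylcyclopentyl]-4-methylpent-4-en-1-one | CC1(C)[C@H](O)CC[C@@]1(C)C(=O)CCC(C)=C | intermediate
13 | (3R)-2,2,3-trimethyl-3-(4-methylpent-4-enoyl)cyclopentan-1-one | CC1(C)C(=O)CC[C@@]1(C)C(=O)CCC(C)=C | intermediate
14 | 3-endo-allyl-4,7,7-trimethyl-3-(3-methylbut-3-en-1-yl)-1-(trimethylsilyloxy)-2-oxabicyclo[2.2.1]heptane | C=CC[C@@]1(CCC(C)=C)O[C@@]2(O[Si](C)(C)C)CC[C@]1(C)C2(C)C | intermediate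
15 | (3R)-3-[(4R)-4-hydroxy-7-methylocta-1,7-dien-4-yl]-2,2,3-trimethylcyclopentan-1-one | CC1(C)C(=O)CC[C@@]1(C)[C@](O)(CC=C)CCC(C)=C | intermediate
16 | (3R)-3-[(1R)-1-hydroxy-4-methylcyclohex-3-en-1-yl]-2,2,3-trimethylcyclopentan-1-one | CC1(C)C(=O)CC[C@@]1(C)[C@@]1(O)CCC(C)=CC1 | intermediate
17 | (4R)-4-[(1R)-1-hydroxy-4-methylcyclohex-3-en-1-yl]-4,5,5-trimethylcyclopent-1-en-1-yl trifluoromethanesulfonate | CC1(C)C(OS(=O)(=O)C(F)(F)F)=CC[C@@]1(C)[C@@]1(O)CCC(C)=CC1 | intermediate
18 | (1R)-1-[(1R)-3-bromo-1,2,2-trimethylcyclopent-3-en-1-yl]-4-methylcyclohex-3-en-1-ol | CC1(C)C(Br)=CC[C@@]1(C)[C@@]1(O)CCC(C)=CC1 | intermediate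
19 | (1R,3S,4S)-3-bromo-1-[(1R)-3-bromo-1,2,2-trimethylcyclopent-3-en-1-yl]-4-chloro-4-methylcyclohexan-1-ol | CC1(C)C(Br)=CC[C@@]1(C)[C@@]1(O)CC[C@](C)(Cl)[C@@H](Br)C1 | intermediate
20 | (1R,3S,4S)-3-bromo-1-[(1R,3S)-3-bromo-1,2,2-trimethylcyclopentyl]-4-chloro-4-methylcyclohexan-1-ol | CC1(C)[C@@H](Br)CC[C@@]1(C)[C@@]1(O)CC[C@](C)(Cl)[C@@H](Br)C1 | target

## Step count and risks

Total steps: 13. Longest linear sequence: 12 steps (steps 1, 2 and 4 to 13); step 3 is the one-step side branch.

Steps most likely to fail:

1. Step 4 (proposed new method). What may go wrong: cationic oligomerisation of the vinyl ether, capture of the allyl cation at its fully substituted end, stalling at a cyclic acetal formed by the silyloxy oxygen, or weak relay of chirality from the auxiliary to the quaternary carbon. The fallback makes the two bonds one after the other with established reaction types; it sets out from 5 and returns at 10. 5 is coupled with (ethenyloxy)trimethylsilane under Et3SiOTf catalysis (SN1 alkylation of a silyl enol ether by a tertiary allylic cation) to give the aldehyde 5-methyl-4-[2-(triethylsilyloxy)propan-2-yl]hex-4-enal F1. The enantiomer of 6 that gives (1R,3R)-10 is silylated (Me3SiCl, imidazole) to trimethyl(1-phenylethoxy)silane F2. F1 and F2 with Me3SiOTf in CH2Cl2 at −78 °C form oxocarbenium ion 9 by the usual silyl ether acetalisation pathway, and 9 undergoes the pinacol-terminated Prins cyclisation to 10.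

2. Step 8 (proposed new method). What may go wrong: poor facial selectivity because the open-chain ketone reacts instead of the bridged oxocarbenium ion, or intramolecular Prins capture of that ion by the side-chain alkene. The fallback avoids the bridge; it sets out from 12 and returns at 16. CH2=CHCH2MgBr (3 equiv, THF, −78 °C) adds to the ketone of 12 to give (1R,3R)-3-[(4R)-4-hydroxy-7-methylocta-1,7-dien-4-yl]-2,2,3-trimethylcyclopentan-1-ol F3 together with its epimer at the new carbinol carbon, which is removed by chromatography (a chiral B-allylborane can be used instead to bias the addition). Ring-closing metathesis with the second-generation Grubbs catalyst gives (1R)-1-[(1R,3R)-3-hydroxy-1,2,2-trimethylcyclopentyl]-4-methylcyclohex-3-en-1-ol F4, and (n-Pr4N)RuO4 with N-methylmorpholine N-oxide oxidises only the secondary alcohol to give 16.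

3. Step 12 (proposed new method). What may go wrong: capture of the bromonium ion by the alkoxide oxygen to give a bridged ether, or external diaxial chloride attack that delivers the halogens to the wrong faces. The fallback makes the oxygen bridge on purpose and then replaces it; it sets out from 18 and returns at 19. NBS alone in CH2Cl2 gives by bromoetherification (known for 4-hydroxy-1-methylcyclohexenes) the bridged bromo ether 2-endo-bromo-4-[(1R)-3-bromo-1,2,2-trimethylcyclopent-3-en-1-yl]-1-methyl-7-oxabicyclo[2.2.1]heptane F5. BCl3 in CH2Cl2 at −78 °C (boron trihalide cleavage of a tertiary ether) then breaks the C–O bond at the methyl-bearing bridgehead, with the anti bromine assisting ionisation and chloride returning from the boron-bound oxygen face, to give 19 after aqueous work-up.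

Further compounds

F1 | step 4 | 5-methyl-4-[2-(triethylsilyloxy)propan-2-yl]hex-4-enal | O=CCCC(=C(C)C)C(C)(C)O[Si](CC)(CC)CC
F2 | step 4 | trimethyl(1-phenylethoxy)silane | CC(O[Si](C)(C)C)c1ccccc1
F3 | step 8 | (1R,3R)-3-[(4R)-4-hydroxy-7-methylocta-1,7-dien-4-yl]-2,2,3-trimethylcyclopentan-1-ol | CC1(C)[C@H](O)CC[C@@]1(C)[C@](O)(CC=C)CCC(C)=C
F4 | step 8 | (1R)-1-[(1R,3R)-3-hydroxy-1,2,2-trimethylcyclopentyl]-4-methylcyclohex-3-en-1-ol | CC1(C)[C@H](O)CC[C@@]1(C)[C@@]1(O)CCC(C)=CC1
F5 | step 12 | 2-endo-bromo-4-[(1R)-3-bromo-1,2,2-trimethylcyclopent-3-en-1-yl]-1-methyl-7-oxabicyclo[2.2.1]heptane | CC1(C)C(Br)=CC[C@@]1(C)[C@]12CC[C@](C)(O1)[C@@H](Br)C2
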